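**Retrosynthetic overview**
1. Target ⇐ phenol desilylation, O‑acetylation and enone‑selective 1,2‑reduction of a 3‑methoxybicyclo[3.2.1]oct‑3‑ene‑2,8‑dione, itself from O‑methylation of the diosphenol of a 2,3,8‑trione.
2. The six‑membered ring (second and last ring) is closed by an intramolecular aldol, C1 enolate onto the C2 aldehyde, of a cyclopentanone keto‑aldehyde.
3. Key fragment union: intermolecular Mukaiyama–Michael addition of a tetrasubstituted cyclopentanone silyl enol ether to acrolein, forming the C5–C4 bond and the quaternary C5.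
4. The cyclopentanone (first ring, present from the start) comes from (R)‑4‑silyloxycyclopentenone: trans aryl‑cuprate addition (C7), Rubottom oxidation and O‑methylation (C1), silanol elimination, α‑iodination/Stille allylation (C5), trans methyl‑cuprate addition (C6).

Convention used throughout: bicyclic core numbered C1 (OMe bridgehead), C2–C4 (three‑carbon bridge), C5 (allyl bridgehead), C6 (Me), C7 (aryl), C8 (bridging C=O); Ar* = 3,5‑dimethoxy‑4‑(triisopropylsilyloxy)phenyl. Assumption: enantiopure (R)‑4‑(tert‑butyldimethylsilyloxy)cyclopent‑2‑enone is bought as the commercial prostaglandin building block.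

**Step 1**
Reactants: 1 4‑bromo‑2,6‑dimethoxyphenol
Product: 2 (4‑bromo‑2,6‑dimethoxyphenoxy)triisopropylsilane
Conditions: TIPSOTf, 2,6‑lutidine, CH2Cl2, 0 °C → rt
Reagents that add atoms: triisopropylsilyl trifluoromethanesulfonate, CC(C)[Si](C(C)C)(C(C)C)OS(=O)(=O)C(F)(F)F
Why: O‑silylation of the hindered phenol with the silyl triflate gives a base‑ and organometallic‑stable aryl silyl ether that is removable at the end with fluoride.

**Step 2**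
Reactants: 2 (4‑bromo‑2,6‑dimethoxyphenoxy)triisopropylsilane; 3 (4R)‑4‑(tert‑butyldimethylsilyloxy)cyclopent‑2‑en‑1‑one
Product: 5 (3S,4R)‑3‑Ar*‑4‑(tert‑butyldimethylsilyloxy)‑1‑(trimethylsilyloxy)cyclopent‑1‑ene, via aryl Grignard reagent 4 (not isolated)
Conditions: Mg, THF, 50 °C; then CuBr·SMe2 (10 mol %), TMSCl, 3, THF, −78 → −40 °C; Et3N quench
Reagents that add atoms: magnesium, [Mg] (into 4); chlorotrimethylsilane, C[Si](C)(C)Cl
Why: Copper‑catalysed conjugate addition of the aryl Grignard with in situ silyl trapping delivers the aryl group anti to the C4 silyloxy group (sets C7) and fixes the enolate regiochemistry as the silyl enol ether.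

**Step 3**
Reactants: 5 (3S,4R)‑3‑Ar*‑4‑(tert‑butyldimethylsilyloxy)‑1‑(trimethylsilyloxy)cyclopent‑1‑ene
Product: 8 (2R,3R,4R)‑4‑(tert‑butyldimethylsilyloxy)‑2‑hydroxy‑3‑Ar*‑cyclopentan‑1‑one, via silyloxy epoxide 6 (not isolated), via 2‑silyloxy ketone 7 (not isolated)
Conditions: mCPBA, hexane/CH2Cl2, −15 → 0 °C; then 10 % aq. citric acid, THF, 0 °C
Reagents that add atoms: 3‑chloroperoxybenzoic acid, OOC(=O)c1cccc(Cl)c1
Why: Rubottom oxidation epoxidises the electron‑rich enol ether anti to the adjacent aryl group and, after silyl migration and hydrolysis, gives the 2,3‑trans α‑hydroxy ketone; this centre is later re‑formed in the aldol.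

**Step 4**
Reactants: 8 (2R,3R,4R)‑4‑(tert‑butyldimethylsilyloxy)‑2‑hydroxy‑3‑Ar*‑cyclopentan‑1‑one
Product: 9 (2R,3R,4R)‑4‑(tert‑butyldimethylsilyloxy)‑2‑methoxy‑3‑Ar*‑cyclopentan‑1‑one
Conditions: Me3OBF4, 1,8‑bis(dimethylamino)naphthalene, 4 Å MS, CH2Cl2, rt
Reagents that add atoms: trimethyloxonium tetrafluoroborate, C[O+](C)C.F[B-](F)(F)F
Why: Meerwein‑salt O‑methylation under non‑nucleophilic buffering etherifies the secondary alcohol without enolising or eliminating the β‑silyloxy ketone.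

**Step 5**
Reactants: 9 (2R,3R,4R)‑4‑(tert‑butyldimethylsilyloxy)‑2‑methoxy‑3‑Ar*‑cyclopentan‑1‑one
Product: 10 (4R,5R)‑5‑methoxy‑4‑Ar*‑cyclopent‑2‑en‑1‑one
Conditions: DBU, CH2Cl2, 0 °C
Reagents that add atoms: none
Why: E1cB β‑elimination of the silanol through the only CH2 α‑position unveils the enone on the side away from the methoxy group, leaving the C7 aryl stereocentre untouched.

**Step 6**
Reactants: 10 (4R,5R)‑5‑methoxy‑4‑Ar*‑cyclopent‑2‑en‑1‑one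
Product: 11 (4R,5R)‑2‑iodo‑5‑methoxy‑4‑Ar*‑cyclopent‑2‑en‑1‑one
Conditions: I2, pyridine/CH2Cl2 (1:1), 0 °C → rt
Reagents that add atoms: iodine, II
Why: Johnson α‑iodination (pyridine conjugate addition, enolate iodination, elimination) functionalises only the enone α‑carbon under mild, weakly basic conditions.

**Step 7**
Reactants: 11 (4R,5R)‑2‑iodo‑5‑methoxy‑4‑Ar*‑cyclopent‑2‑en‑1‑one; 12 allyltributylstannane
Product: 13 (4R,5R)‑5‑methoxy‑2‑(prop‑2‑enyl)‑4‑Ar*‑cyclopent‑2‑en‑1‑one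
Conditions: Pd2(dba)3 (2.5 mol %), AsPh3, CuI (10 mol %), NMP, rt → 45 °C
Reagents that add atoms: none
Why: Stille coupling (oxidative addition of the vinyl C–I bond to zerovalent palladium, copper‑assisted transmetalation, reductive elimination) installs the allyl group at C5 under neutral conditions.

**Step 8**
Reactants: 13 (4R,5R)‑5‑methoxy‑2‑(prop‑2‑enyl)‑4‑Ar*‑cyclopent‑2‑en‑1‑one
Product: 14 [(3S,4R,5R)‑5‑methoxy‑3‑methyl‑2‑(prop‑2‑enyl)‑4‑Ar*‑cyclopent‑1‑en‑1‑yl]oxy(trimethyl)silane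
Conditions: Me2CuLi (from MeLi and CuI, Et2O, 0 °C), TMSCl, THF, −78 °C; Et3N, hexane work‑up
Reagents that add atoms: lithium dimethylcuprate, [Li+].C[Cu-]C; chlorotrimethylsilane, C[Si](C)(C)Cl
Why: TMSCl‑accelerated Gilman conjugate addition places the methyl group anti to the adjacent aryl group (sets C6, trans to C7) and gives the tetrasubstituted C5 enol ether regiospecifically.

**Step 9**
Reactants: 14 [(3S,4R,5R)‑5‑methoxy‑3‑methyl‑2‑(prop‑2‑enyl)‑4‑Ar*‑cyclopent‑1‑en‑1‑yl]oxy(trimethyl)silane; 15 acrolein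
Product: 16 3‑[(1S,2S,3R,4R)‑4‑methoxy‑2‑methyl‑5‑oxo‑1‑(prop‑2‑enyl)‑3‑Ar*‑cyclopentyl]propanal
Conditions: 15 (3 equiv), (S)‑5‑benzyl‑2,2,3‑trimethylimidazolidin‑4‑one·CF3CO2H (first‑generation MacMillan imidazolidinone, 20 mol %), CH2Cl2/i‑PrOH, −30 → 0 °C
Reagents that add atoms: none
Why: Iminium‑catalysed Mukaiyama–Michael addition allows only 1,4‑attack on acrolein, and the enol ether reacts at C5 on the face anti to the adjacent C6 methyl group, so the new chain is trans to methyl and cis to the aryl group (sets quaternary C5).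

**Step 10**
Reactants: 16 3‑[(1S,2S,3R,4R)‑4‑methoxy‑2‑methyl‑5‑oxo‑1‑(prop‑2‑enyl)‑3‑Ar*‑cyclopentyl]propanal
Product: 17 (1S,5S,6S,7R)‑2‑hydroxy‑1‑methoxy‑6‑methyl‑5‑(prop‑2‑enyl)‑7‑Ar*‑bicyclo[3.2.1]octan‑8‑one (both C2 epimers, carried on together)
Conditions: K2CO3 (0.5 equiv), MeOH/THF, 0 °C, 0.02 M
Reagents that add atoms: none
Why: Intramolecular aldol addition: the ketone can enolise only toward C1 and the tether forces C1–C2 bond formation on the face already bearing the chain, fixing the C1 bridgehead with the aryl group endo and the methyl group exo.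

**Step 11**
Reactants: 17 (1S,5S,6S,7R)‑2‑hydroxy‑1‑methoxy‑6‑methyl‑5‑(prop‑2‑enyl)‑7‑Ar*‑bicyclo[3.2.1]octan‑8‑one
Product: 18 (1S,5S,6S,7R)‑1‑methoxy‑6‑methyl‑5‑(prop‑2‑enyl)‑7‑Ar*‑bicyclo[3.2.1]octane‑2,8‑dione
Conditions: Dess–Martin periodinane, CH2Cl2, rt
Reagents that add atoms: none
Why: Dess–Martin oxidation converts both ketol epimers into one diketone under neutral conditions that spare the non‑enolisable β‑diketone, the alkene and the silyl ether.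

**Step 12**
Reactants: 18 (1S,5S,6S,7R)‑1‑methoxy‑6‑methyl‑5‑(prop‑2‑enyl)‑7‑Ar*‑bicyclo[3.2.1]octane‑2,8‑dione
Product: 20 (1R,5R,6S,7R)‑3‑hydroxy‑1‑methoxy‑6‑methyl‑5‑(prop‑2‑enyl)‑7‑Ar*‑bicyclo[3.2.1]octane‑2,8‑dione (C3 epimers), via potassium enolate 19 (not isolated)
Conditions: KN(SiMe3)2, THF, −78 °C; 2‑(phenylsulfonyl)‑3‑phenyloxaziridine, −78 °C; AcOH
Reagents that add atoms: 2‑(phenylsulfonyl)‑3‑phenyloxaziridine, O=S(=O)(c1ccccc1)N1OC1c1ccccc1; potassium bis(trimethylsilyl)amide, C[Si](C)(C)[N-][Si](C)(C)C.[K+] (potassium into 19)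
Why: Davis enolate hydroxylation; C3 is the only enolisable position because both bridgeheads are quaternary, and the amide base is non‑nucleophilic so it does not cleave the β‑diketone.

**Step 13**
Reactants: 20 (1R,5R,6S,7R)‑3‑hydroxy‑1‑methoxy‑6‑methyl‑5‑(prop‑2‑enyl)‑7‑Ar*‑bicyclo[3.2.1]octane‑2,8‑dione
Product: 22 (1R,5S,6S,7R)‑3‑hydroxy‑1‑methoxy‑6‑methyl‑5‑(prop‑2‑enyl)‑7‑Ar*‑bicyclo[3.2.1]oct‑3‑ene‑2,8‑dione, via 2,3,8‑trione 21 (not isolated)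
Conditions: Dess–Martin periodinane, CH2Cl2, rt
Reagents that add atoms: none
Why: Oxidation of the acyloin gives the 1,2‑diketone, which can enolise only toward C4 and so tautomerises to the conjugated diosphenol with the C3=C4 double bond.

**Step 14**
Reactants: 22 (1R,5S,6S,7R)‑3‑hydroxy‑1‑methoxy‑6‑methyl‑5‑(prop‑2‑enyl)‑7‑Ar*‑bicyclo[3.2.1]oct‑3‑ene‑2,8‑dione
Product: 23 (1R,5S,6S,7R)‑1,3‑dimethoxy‑6‑methyl‑5‑(prop‑2‑enyl)‑7‑Ar*‑bicyclo[3.2.1]oct‑3‑ene‑2,8‑dione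
Conditions: Me2SO4, K2CO3, acetone, rt
Reagents that add atoms: dimethyl sulfate, COS(=O)(=O)OC
Why: O‑alkylation of the acidic diosphenol with a hard methylating agent gives the α‑methoxy enone regiospecifically, in dry acetone with no nucleophile to attack the β‑diketone or the aryl silyl ether.

**Step 15**
Reactants: 23 (1R,5S,6S,7R)‑1,3‑dimethoxy‑6‑methyl‑5‑(prop‑2‑enyl)‑7‑Ar*‑bicyclo[3.2.1]oct‑3‑ene‑2,8‑dione
Product: 24 (1S,2R,5S,6S,7R)‑2‑hydroxy‑1,3‑dimethoxy‑6‑methyl‑5‑(prop‑2‑enyl)‑7‑Ar*‑bicyclo[3.2.1]oct‑3‑en‑8‑one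
Conditions: NaBH4, CeCl3·7H2O, MeOH, −78 °C
Reagents that add atoms: none
Why: Luche 1,2‑reduction takes the CeCl3‑activated enone carbonyl in preference to the C8 ketone (flanked by two quaternary bridgeheads and the exo methyl), and hydride enters from the C8 side because the endo aryl group blocks the other face, giving the (2R) alcohol syn to the C6–C7 bridge.

**Step 16**
Reactants: 24 (1S,2R,5S,6S,7R)‑2‑hydroxy‑1,3‑dimethoxy‑6‑methyl‑5‑(prop‑2‑enyl)‑7‑Ar*‑bicyclo[3.2.1]oct‑3‑en‑8‑one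
Product: 25 [(1S,2R,5S,6S,7R)‑1,3‑dimethoxy‑6‑methyl‑8‑oxo‑5‑(prop‑2‑enyl)‑7‑Ar*‑bicyclo[3.2.1]oct‑3‑en‑2‑yl] acetate
Conditions: Ac2O, DMAP (cat.), pyridine, rt
Reagents that add atoms: acetic anhydride, CC(=O)OC(C)=O
Why: DMAP‑catalysed acylation esterifies the only free hydroxyl with retention at C2 while the phenol is still silyl‑protected.

**Step 17**
Reactants: 25 [(1S,2R,5S,6S,7R)‑1,3‑dimethoxy‑6‑methyl‑8‑oxo‑5‑(prop‑2‑enyl)‑7‑Ar*‑bicyclo[3.2.1]oct‑3‑en‑2‑yl] acetate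
Product: 26 [(1S,2R,5S,6S,7R)‑7‑(4‑hydroxy‑3,5‑dimethoxyphenyl)‑1,3‑dimethoxy‑6‑methyl‑8‑oxo‑5‑(prop‑2‑enyl)bicyclo[3.2.1]oct‑3‑en‑2‑yl] acetate (CNP0373655.1)
Conditions: Bu4NF, AcOH, THF, 0 °C
Reagents that add atoms: none
Why: Buffered fluoride desilylation cleaves the aryl Si–O bond selectively, leaving the acetate, enol ether, ketone and allyl group intact.

**Compound list**
1 | 4‑bromo‑2,6‑dimethoxyphenol | Oc1c(OC)cc(Br)cc1OC | starting material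
2 | (4‑bromo‑2,6‑dimethoxyphenoxy)triisopropylsilane | Brc1cc(OC)c(O[Si](C(C)C)(C(C)C)C(C)C)c(OC)c1 | intermediate
3 | (4R)‑4‑(tert‑butyldimethylsilyloxy)cyclopent‑2‑en‑1‑one | O=C1C=C[C@H](O[Si](C)(C)C(C)(C)C)C1 | starting material
4 | [3,5‑dimethoxy‑4‑(triisopropylsilyloxy)phenyl]magnesium bromide | Br[Mg]c1cc(OC)c(O[Si](C(C)C)(C(C)C)C(C)C)c(OC)c1 | intermediate
5 | (3S,4R)‑3‑Ar*‑4‑(tert‑butyldimethylsilyloxy)‑1‑(trimethylsilyloxy)cyclopent‑1‑ene (aryl/OTBS trans) | C[Si](C)(C)OC1=C[C@@H](c2cc(OC)c(O[Si](C(C)C)(C(C)C)C(C)C)c(OC)c2)[C@H](O[Si](C)(C)C(C)(C)C)C1 | intermediate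
6 | 4‑Ar*‑3‑(tert‑butyldimethylsilyloxy)‑1‑(trimethylsilyloxy)‑6‑oxabicyclo[3.1.0]hexane, epoxide oxygen trans to the aryl group | C[Si](C)(C)O[C@@]12O[C@@H]1[C@@H](c3cc(OC)c(O[Si](C(C)C)(C(C)C)C(C)C)c(OC)c3)[C@H](O[Si](C)(C)C(C)(C)C)C2 | intermediate
7 | (2R,3S,4R)‑4‑(tert‑butyldimethylsilyloxy)‑3‑Ar*‑2‑(trimethylsilyloxy)cyclopentan‑1‑one (all‑trans) | O=C1[C@H](O[Si](C)(C)C)[C@@H](c2cc(OC)c(O[Si](C(C)C)(C(C)C)C(C)C)c(OC)c2)[C@H](O[Si](C)(C)C(C)(C)C)C1 | intermediate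
8 | (2R,3R,4R)‑4‑(tert‑butyldimethylsilyloxy)‑2‑hydroxy‑3‑Ar*‑cyclopentan‑1‑one (all‑trans) | O=C1[C@H](O)[C@@H](c2cc(OC)c(O[Si](C(C)C)(C(C)C)C(C)C)c(OC)c2)[C@H](O[Si](C)(C)C(C)(C)C)C1 | intermediate
9 | (2R,3R,4R)‑4‑(tert‑butyldimethylsilyloxy)‑2‑methoxy‑3‑Ar*‑cyclopentan‑1‑one | O=C1[C@H](OC)[C@@H](c2cc(OC)c(O[Si](C(C)C)(C(C)C)C(C)C)c(OC)c2)[C@H](O[Si](C)(C)C(C)(C)C)C1 | intermediate
10 | (4R,5R)‑5‑methoxy‑4‑Ar*‑cyclopent‑2‑en‑1‑one (trans) | O=C1[C@H](OC)[C@@H](c2cc(OC)c(O[Si](C(C)C)(C(C)C)C(C)C)c(OC)c2)C=C1 | intermediate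
11 | (4R,5R)‑2‑iodo‑5‑methoxy‑4‑Ar*‑cyclopent‑2‑en‑1‑one | O=C1[C@H](OC)[C@@H](c2cc(OC)c(O[Si](C(C)C)(C(C)C)C(C)C)c(OC)c2)C=C1I | intermediate
12 | allyltributylstannane | C=CC[Sn](CCCC)(CCCC)CCCC | starting material
13 | (4R,5R)‑5‑methoxy‑2‑(prop‑2‑enyl)‑4‑Ar*‑cyclopent‑2‑en‑1‑one | O=C1[C@H](OC)[C@@H](c2cc(OC)c(O[Si](C(C)C)(C(C)C)C(C)C)c(OC)c2)C=C1CC=C | intermediate
14 | [(3S,4R,5R)‑5‑methoxy‑3‑methyl‑2‑(prop‑2‑enyl)‑4‑Ar*‑cyclopent‑1‑en‑1‑yl]oxy(trimethyl)silane (Me/aryl trans, aryl/OMe trans) | C=CCC1=C(O[Si](C)(C)C)[C@H](OC)[C@@H](c2cc(OC)c(O[Si](C(C)C)(C(C)C)C(C)C)c(OC)c2)[C@@H]1C | intermediate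
15 | acrolein (prop‑2‑enal) | C=CC=O | starting material
16 | 3‑[(1S,2S,3R,4R)‑4‑methoxy‑2‑methyl‑5‑oxo‑1‑(prop‑2‑enyl)‑3‑Ar*‑cyclopentyl]propanal (allyl cis to methyl, oxopropyl chain cis to aryl) | O=C1[C@H](OC)[C@@H](c2cc(OC)c(O[Si](C(C)C)(C(C)C)C(C)C)c(OC)c2)[C@H](C)[C@@]1(CC=C)CCC=O | intermediate
17 | (1S,5S,6S,7R)‑2‑hydroxy‑1‑methoxy‑6‑methyl‑5‑(prop‑2‑enyl)‑7‑Ar*‑bicyclo[3.2.1]octan‑8‑one (7‑endo aryl, 6‑exo methyl; C2 epimer mixture) | C=CC[C@]12CCC(O)[C@](OC)(C1=O)[C@@H](c1cc(OC)c(O[Si](C(C)C)(C(C)C)C(C)C)c(OC)c1)[C@@H]2C | intermediate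
18 | (1S,5S,6S,7R)‑1‑methoxy‑6‑methyl‑5‑(prop‑2‑enyl)‑7‑Ar*‑bicyclo[3.2.1]octane‑2,8‑dione | C=CC[C@]12CCC(=O)[C@](OC)(C1=O)[C@@H](c1cc(OC)c(O[Si](C(C)C)(C(C)C)C(C)C)c(OC)c1)[C@@H]2C | intermediate
19 | potassium C2–C3 enolate of 18 (bridgehead, C6 and C7 configurations as in 18) | C=CC[C@]12CC=C([O-])[C@](OC)(C1=O)[C@@H](c1cc(OC)c(O[Si](C(C)C)(C(C)C)C(C)C)c(OC)c1)[C@@H]2C.[K+] | intermediate
20 | (1R,5R,6S,7R)‑3‑hydroxy‑1‑methoxy‑6‑methyl‑5‑(prop‑2‑enyl)‑7‑Ar*‑bicyclo[3.2.1]octane‑2,8‑dione (C3 epimer mixture; same spatial arrangement as 18) | C=CC[C@]12CC(O)C(=O)[C@](OC)(C1=O)[C@@H](c1cc(OC)c(O[Si](C(C)C)(C(C)C)C(C)C)c(OC)c1)[C@@H]2C | intermediate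
21 | (1R,5R,6S,7R)‑1‑methoxy‑6‑methyl‑5‑(prop‑2‑enyl)‑7‑Ar*‑bicyclo[3.2.1]octane‑2,3,8‑trione | C=CC[C@]12CC(=O)C(=O)[C@](OC)(C1=O)[C@@H](c1cc(OC)c(O[Si](C(C)C)(C(C)C)C(C)C)c(OC)c1)[C@@H]2C | intermediate
22 | (1R,5S,6S,7R)‑3‑hydroxy‑1‑methoxy‑6‑methyl‑5‑(prop‑2‑enyl)‑7‑Ar*‑bicyclo[3.2.1]oct‑3‑ene‑2,8‑dione (diosphenol) | C=CC[C@]12C=C(O)C(=O)[C@](OC)(C1=O)[C@@H](c1cc(OC)c(O[Si](C(C)C)(C(C)C)C(C)C)c(OC)c1)[C@@H]2C | intermediate
23 | (1R,5S,6S,7R)‑1,3‑dimethoxy‑6‑methyl‑5‑(prop‑2‑enyl)‑7‑Ar*‑bicyclo[3.2.1]oct‑3‑ene‑2,8‑dione | C=CC[C@]12C=C(OC)C(=O)[C@](OC)(C1=O)[C@@H](c1cc(OC)c(O[Si](C(C)C)(C(C)C)C(C)C)c(OC)c1)[C@@H]2C | intermediate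
24 | (1S,2R,5S,6S,7R)‑2‑hydroxy‑1,3‑dimethoxy‑6‑methyl‑5‑(prop‑2‑enyl)‑7‑Ar*‑bicyclo[3.2.1]oct‑3‑en‑8‑one (OH syn to the C6–C7 bridge) | C=CC[C@]12C=C(OC)[C@@H](O)[C@](OC)(C1=O)[C@@H](c1cc(OC)c(O[Si](C(C)C)(C(C)C)C(C)C)c(OC)c1)[C@@H]2C | intermediate
25 | [(1S,2R,5S,6S,7R)‑1,3‑dimethoxy‑6‑methyl‑8‑oxo‑5‑(prop‑2‑enyl)‑7‑Ar*‑bicyclo[3.2.1]oct‑3‑en‑2‑yl] acetate | C=CC[C@]12C=C(OC)[C@@H](OC(C)=O)[C@](OC)(C1=O)[C@@H](c1cc(OC)c(O[Si](C(C)C)(C(C)C)C(C)C)c(OC)c1)[C@@H]2C | intermediate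
26 | [(1S,2R,5S,6S,7R)‑7‑(4‑hydroxy‑3,5‑dimethoxyphenyl)‑1,3‑dimethoxy‑6‑methyl‑8‑oxo‑5‑(prop‑2‑enyl)bicyclo[3.2.1]oct‑3‑en‑2‑yl] acetate | C=CC[C@]12C=C(OC)[C@@H](OC(C)=O)[C@](OC)(C1=O)[C@@H](c1cc(OC)c(O)c(OC)c1)[C@@H]2C | target

**Totals**
Total steps: 17. Longest linear sequence: 17 steps (1 → 26); the enone 3 joins at step 2, the stannane 12 at step 7 and acrolein 15 at step 9.

**Three steps most likely to fail, with fallbacks**

Step 9 (Michael addition forming the quaternary C5). Risks are slow attack at the congested enol ether carbon, protodesilylation of 14 by the acidic co‑catalyst, and incomplete facial selectivity. The fallback sets out from 14 and replaces the conjugate addition by an enolate alkylation. MeLi in THF at 0 °C cleaves the silyl enol ether to the regiodefined lithium enolate F1. This is alkylated with 2‑(2‑iodoethyl)‑1,3‑dioxolane in THF/DMPU, again anti to the C6 methyl group, to give the dioxolane‑protected keto aldehyde F2. Aqueous oxalic acid in THF removes the acetal, and the route is rejoined at 16.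

Step 10 (intramolecular aldol onto a hindered α‑methoxy ketone). Risks are a sluggish C1 enolisation, intermolecular aldehyde self‑condensation and an unfavourable ketol/retro‑aldol balance. The fallback sets out from 16 and closes the ring at the acyl oxidation level. Pinnick oxidation (NaClO2, NaH2PO4, 2‑methylbut‑2‑ene) gives the keto acid F3, and TMSCHN2 in MeOH/toluene gives the keto methyl ester F4. Intramolecular Claisen (Dieckmann) condensation with LiN(SiMe3)2 (2.2 equiv, THF, −78 → 0 °C) is driven by enolisation of the product at C3 and forms the C1–C2 bond directly. The route is rejoined at 18, bypassing 17.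

Step 12 (enolate hydroxylation next to a non‑enolisable β‑diketone). Risks are retro‑Claisen opening, addition of the enolate to the sulfonimine by‑product, and over‑oxidation. The fallback sets out from 18 and avoids enolate oxidation. Condensation with tert‑butoxybis(dimethylamino)methane in toluene at 80 °C gives the (E)‑enaminone F5. Photooxygenation (O2, tetraphenylporphyrin, hν, CH2Cl2, −78 °C) cleaves the enamine double bond to the trione 21, which tautomerises, and the route is rejoined at 22.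

**Further compounds**
F1 | step 9 | lithium (3S,4R,5R)‑5‑methoxy‑3‑methyl‑2‑(prop‑2‑enyl)‑4‑Ar*‑cyclopent‑1‑en‑1‑olate | C=CCC1=C([O-])[C@H](OC)[C@@H](c2cc(OC)c(O[Si](C(C)C)(C(C)C)C(C)C)c(OC)c2)[C@@H]1C.[Li+]
F2 | step 9 | (2S,3S,4R,5R)‑2‑[2‑(1,3‑dioxolan‑2‑yl)ethyl]‑5‑methoxy‑3‑methyl‑2‑(prop‑2‑enyl)‑4‑Ar*‑cyclopentan‑1‑one | O=C1[C@H](OC)[C@@H](c2cc(OC)c(O[Si](C(C)C)(C(C)C)C(C)C)c(OC)c2)[C@H](C)[C@@]1(CC=C)CCC3OCCO3
F3 | step 10 | 3‑[(1S,2S,3R,4R)‑4‑methoxy‑2‑methyl‑5‑oxo‑1‑(prop‑2‑enyl)‑3‑Ar*‑cyclopentyl]propanoic acid | O=C1[C@H](OC)[C@@H](c2cc(OC)c(O[Si](C(C)C)(C(C)C)C(C)C)c(OC)c2)[C@H](C)[C@@]1(CC=C)CCC(O)=O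
F4 | step 10 | methyl 3‑[(1S,2S,3R,4R)‑4‑methoxy‑2‑methyl‑5‑oxo‑1‑(prop‑2‑enyl)‑3‑Ar*‑cyclopentyl]propanoate | O=C1[C@H](OC)[C@@H](c2cc(OC)c(O[Si](C(C)C)(C(C)C)C(C)C)c(OC)c2)[C@H](C)[C@@]1(CC=C)CCC(=O)OC
F5 | step 12 | (E)‑3‑(dimethylaminomethylidene)‑1‑methoxy‑6‑methyl‑5‑(prop‑2‑enyl)‑7‑Ar*‑bicyclo[3.2.1]octane‑2,8‑dione (ring configuration as in 18) | C=CC[C@]12C/C(=C\N(C)C)C(=O)[C@](OC)(C1=O)[C@@H](c1cc(OC)c(O[Si](C(C)C)(C(C)C)C(C)C)c(OC)c1)[C@@H]2C
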